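Time comes first. From 0.667 h to 8.00 h the blue readings of complex with one exchanged lie between 63% and 68%, and the teal readings from 2.00 h on scatter about a lower level. The bench habit is therefore to take each level as the end state and assume it still stands at 15 h.

| flask | starting complex | incoming ligand | remark | time |
|---|---|---|---|---|
| blue | 18 mM | 30 mM | run made earlier |  |
| teal | 18 mM | 60 mM | run made earlier |  |
| Saturday's | 18 mM | 36.0 mM |  | 15 h |
| Tuesday's | 18 mM | 45.0 mM |  | 15 h |
| Wednesday's | 18 mM | 72.0 mM |  | 15 h |

| blue: time / h | blue: complex with one exchanged / % | teal: time / h | teal: complex with one exchanged / % |
|---|---|---|---|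
| 0.667 | 65 | 0.417 | 57 |
| 1.00 | 65 | 1.00 | 51 |
| 1.33 | 65 | 2.00 | 47 |
| 2.00 | 68 | 3.00 | 48 |
| 3.00 | 68 | 5.00 | 43 |
| 5.00 | 64 | 6.00 | 44 |
| 8.00 | 63 | 8.00 | 50 |

(each reading ± 2 percentage points)

1. which of these holds the largest part of the starting complex at the end of Saturday's (starting complex / complex with one exchanged / complex with three exchanged / complex with two exchanged)
2. which of these holds the largest part of the starting complex at the end of Tuesday's (starting complex / complex with one exchanged / complex with three exchanged / complex with two exchanged)
3. which of these holds the largest part of the starting complex at the end of Wednesday's (starting complex / complex with one exchanged / complex with three exchanged / complex with two exchanged)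
4. how much complex with one exchanged is there at the end of Wednesday's, in percent of the starting complex charged

The mean of the blue readings is 65.4%, and the teal readings from 2.00 h on give 46.4%. It is easier to work with the fraction left than with the fraction converted: raising the charge from 30 mM to 60 mM leaves 0.709 of the blue level. If incoming ligand thins this level as an absorber thins a beam, the extra charge that divides the level by 2 is 60.5 mM; call this the halving charge.

My reckoning from the blue level gives 61.1% for Saturday's flask and 55.1% for Tuesday's. Each estimate is a majority, and a form holding the majority is the largest whatever the others do.

That rule stops at Wednesday's flask. Its charge is 1.20 times the teal charge, beyond the readings, and the teal level already stands below a majority. The halving charge still gives 40.4% of complex with one exchanged, but it says nothing of how the remainder divides, so my reckoning leaves the largest form there open.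

The forecast puts complex with one exchanged first in Saturday's flask and complex with one exchanged in Tuesday's, calls Wednesday's “past the crossover” with complex with two exchanged first, and gives 40% of complex with one exchanged there.

    starting complex + incoming ligand ⇌ leaving ligand + complex with one exchanged (K = 28.0, k = 0.0630 M⁻¹ s⁻¹)
    complex with one exchanged + incoming ligand ⇌ leaving ligand + complex with two exchanged (K = 0.130, k = 0.0490 M⁻¹ s⁻¹)
    complex with two exchanged + incoming ligand ⇌ leaving ligand + complex with three exchanged (K = 1.70, k = 0.100 M⁻¹ s⁻¹)
    incoming ligand → decomposed reagent (k = 3.00 × 10⁻⁴ s⁻¹)
    2 starting complex → self-condensation product (k = 5.20 × 10⁻⁵ M⁻¹ s⁻¹)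
    leaving ligand → by-product carried off (k = 9.40 × 10⁻⁴ s⁻¹)

Complex with one exchanged ends at 66.1% in Saturday's flask, 60.1% in Tuesday's and 35.5% in Wednesday's, where complex with three exchanged leads with 51.3%. Wednesday's flask keeps 0% of its incoming ligand unbound and holds 33.4 mM of decomposed reagent. Complex with one exchanged in Wednesday's flask stands 5 percentage points below the 40.4% reckoned with the halving charge. For the neighbouring flask with 29 mM of incoming ligand, the halving charge of 60.5 mM applied to the blue level gives 66.2%, and that flask ends with 66.9% of complex with one exchanged.

All runs are simulated on assumed constants, and the scatter is random.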